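**Retrosynthetic overview**
1. Feature: the cyclopentane C1–C2–C3–C4–C5 has its oxygen at C4, the quaternary methyl carbon C1 sits two bonds away, and C5 also bears the oxygenated C6. C2=C3–C4(=O)–C5=C1 is therefore a divinyl ketone whose C5=C1 olefin lies in the seven-membered ring (C1, C5–C10) and whose C4/C6 oxygens form a chelating 1,3-dicarbonyl. Numbering: C1 quaternary fusion carbon, C4 isopropyl carbinol, C5 fusion CH, C6 anisoate carbon, C8 methyl-bearing olefin carbon, C10 acetate carbon.
2. Late stage: the C10 acetate and the C8=C9 olefin come from a C9=C10 olefin by α-epoxidation, selenide opening and selenoxide elimination. The C6 anisoate follows a hydroxyl-directed reduction of the C6 ketone, and the isopropyl group is added to the C4 ketone while C6 is masked as its silyl enol ether.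
3. Key disconnection C1–C2: enantioselective Nazarov cyclization of the 2-acyl cycloheptadienone 16. Its vinyl terminus carries a trimethylsilyl group that activates C2, fixes the C2=C3 olefin and is lost in the step.
4. 16 comes from the C2-symmetric (3R,6R)-3,6-dimethylcyclohept-4-enone 9 by aldol addition, oxidation and selenoxide dehydrogenation. The two α-carbons of 9 are equivalent, so no regiochemistry arises.
5. 9 comes from ring-closing metathesis of dienone 8, built from two copies of an auxiliary-controlled conjugate-addition product. Ring order: seven-membered ring first (step 6), five-membered ring second (step 11).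

Key step: step 11

Assumption: the sense of conrotation that the copper–bis(oxazoline) complex imposes on 16 cannot be assigned in advance; a pilot cyclization is run to find which enantiomer of the ligand delivers 17 and not its C1 epimer.

**Step 1**
Reactants: 1 4-benzyl-1,3-oxazolidin-2-one (one enantiomer); 2 (2E)-but-2-enoyl chloride
Product: 3 4-benzyl-3-[(2E)-but-2-enoyl]-1,3-oxazolidin-2-one
Conditions: n-BuLi, THF, −78 °C; then 2, −78 → 0 °C
Reagents that add atoms: none
Why: N-Acylation of the lithiated oxazolidinone by the acid chloride is the standard entry to enoyl imides and needs no stereocontrol.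

**Step 2**
Reactants: 3 4-benzyl-3-[(2E)-but-2-enoyl]-1,3-oxazolidin-2-one; 4 vinylmagnesium bromide
Product: 5 4-benzyl-3-[(3R)-3-methylpent-4-enoyl]-1,3-oxazolidin-2-one
Conditions: CuBr·SMe2 (1.2 equiv), THF/Me2S, −78 → −20 °C; aq. NH4Cl
Reagents that add atoms: none
Why: Copper-mediated conjugate addition of the vinyl Grignard reagent to the magnesium-chelated s-cis enoyl imide should occur on the face opposite the benzyl group, and the auxiliary is used as whichever enantiomer sets the (R) methyl-bearing centre that becomes C8.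

**Step 3**
Reactants: 5 4-benzyl-3-[(3R)-3-methylpent-4-enoyl]-1,3-oxazolidin-2-one
Product: 6 methyl (3R)-3-methylpent-4-enoate
Conditions: NaOMe (1.1 equiv), MeOH, 0 °C; AcOH
Reagents that add atoms: methanol (as sodium methoxide), CO
Why: Methoxide transesterification attacks the exocyclic imide carbonyl, releases the auxiliary for re-use and cannot touch the β stereocentre, which carries no acidic hydrogen.

**Step 4**
Reactants: 6 methyl (3R)-3-methylpent-4-enoate (two molecules)
Product: 7 methyl (5R)-2-[(2S)-but-3-en-2-yl]-5-methyl-3-oxohept-6-enoate (both C2 epimers)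
Conditions: TiCl4, Bu3N, TMSCl (cat.), CH2Cl2, 0 °C
Reagents that add atoms: none
Why: The titanium-mediated Claisen condensation joins two molecules of the ester through its titanium enolate at 0 °C, the two methyl-bearing centres are not involved, and the new α centre is removed in step 5.

**Step 5**
Reactants: 7 methyl (5R)-2-[(2S)-but-3-en-2-yl]-5-methyl-3-oxohept-6-enoate
Product: 8 (3R,7R)-3,7-dimethylnona-1,8-dien-5-one
Conditions: LiCl, H2O, DMSO, 150 °C
Reagents that add atoms: none
Why: Krapcho dealkoxycarbonylation takes the ester out of the β-keto ester under neutral conditions and leaves the C2-symmetric dienone with two identical arms.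

**Step 6**
Reactants: 8 (3R,7R)-3,7-dimethylnona-1,8-dien-5-one
Product: 9 (3R,6R)-3,6-dimethylcyclohept-4-en-1-one
Conditions: second-generation Grubbs catalyst (3 mol%), CH2Cl2 (5 mM), 40 °C
Reagents that add atoms: none
Why: Ring-closing olefin metathesis of the two terminal vinyl groups closes the seven-membered ring with a cis olefin (the future C9=C10), and since both (R) centres are carried over unchanged the ketone is the trans, C2-symmetric isomer.

**Step 7**
Reactants: 10 (2E)-3-(trimethylsilyl)prop-2-en-1-ol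
Product: 11 (2E)-3-(trimethylsilyl)prop-2-enal
Conditions: MnO2, CH2Cl2, rt
Reagents that add atoms: none
Why: MnO2 oxidises the allylic alcohol to the enal and leaves the vinylsilane and its (E) geometry alone.

**Step 8**
Reactants: 9 (3R,6R)-3,6-dimethylcyclohept-4-en-1-one; 11 (2E)-3-(trimethylsilyl)prop-2-enal
Product: 12 (3S,6R)-2-[(2E)-1-hydroxy-3-(trimethylsilyl)prop-2-en-1-yl]-3,6-dimethylcyclohept-4-en-1-one (epimers at C2 and at the carbinol carbon)
Conditions: LiN(i-Pr)2, THF, −78 °C; then 11; AcOH, −78 °C
Reagents that add atoms: none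
Why: Aldol addition of the kinetic lithium enolate to the enal (1,2-addition) gives one constitution only, because the two α-methylene groups of 9 are exchanged by its C2 axis, and the new centres are erased in steps 9 and 10.

**Step 9**
Reactants: 12 (3S,6R)-2-[(2E)-1-hydroxy-3-(trimethylsilyl)prop-2-en-1-yl]-3,6-dimethylcyclohept-4-en-1-one
Product: 13 (3S,6R)-3,6-dimethyl-2-[(2E)-3-(trimethylsilyl)prop-2-enoyl]cyclohept-4-en-1-one (enolisable at C2)
Conditions: Dess–Martin periodinane, NaHCO3, CH2Cl2, 0 °C → rt
Reagents that add atoms: none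
Why: Dess–Martin oxidation of the β-hydroxy ketone gives the 1,3-diketone under buffered conditions that spare the vinylsilane and the ring olefin.

**Step 10**
Reactants: 13 (3S,6R)-3,6-dimethyl-2-[(2E)-3-(trimethylsilyl)prop-2-enoyl]cyclohept-4-en-1-one
Product: 16 (6R)-3,6-dimethyl-2-[(2E)-3-(trimethylsilyl)prop-2-enoyl]cyclohepta-2,4-dien-1-one, via C5 phenylselenide 14 (not isolated), via selenoxide 15 (not isolated)
Conditions: NaH, THF, 0 °C; PhSeCl, −78 °C; then 30% H2O2, pyridine, CH2Cl2, 0 °C → rt
Reagents that add atoms: none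
Why: The sodium diketonate is selenenylated at C5 on the face away from the neighbouring C1 methyl, so that the derived selenoxide has its only syn β-hydrogen at C1 and selenoxide syn-elimination should give the C5=C1 alkylidene diketone.

**Step 11**
Reactants: 16 (6R)-3,6-dimethyl-2-[(2E)-3-(trimethylsilyl)prop-2-enoyl]cyclohepta-2,4-dien-1-one
Product: 17 (6R,8aS)-4-hydroxy-6,8a-dimethyl-6,8a-dihydroazulen-3(5H)-one (enol form of the 3,4-dione)
Conditions: Cu(SbF6)2 (10 mol%, from CuCl2 and AgSbF6), t-Bu-box [2,2'-(propane-2,2-diyl)bis(4-tert-butyl-4,5-dihydro-1,3-oxazole), 11 mol%, the enantiomer that furnishes the (8aS) centre of 17], HFIP (1,1,1,3,3,3-hexafluoropropan-2-ol, 2 equiv), 4 Å MS, CH2Cl2, 0 °C → rt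
Reagents that add atoms: none
Why: Two-point binding of divalent copper to O4 and O6 of 16 generates the hydroxypentadienyl cation C2=C3–C4–C5=C1, which closes by 4π conrotatory electrocyclization to join C2 to the fully substituted C1; the β-silyl-stabilised oxyallyl cation (charge at C3) then gives up Me3Si to HFIP, which leaves the C2=C3 olefin and, after proton transfer, the enolised diketone 17 and the free catalyst. The closest known reactions are the Lewis-acid-catalysed Nazarov cyclization of 2-acyl and 2-alkoxycarbonyl divinyl ketones with chiral bis(oxazoline)–copper complexes and the silicon-directed Nazarov cyclization of cycloalkenyl β-silylvinyl ketones. The cyclopentenone ring (C1–C2–C3–C4–C5) is closed by this electrocyclization, formally a 5-endo closure that is open only to the pericyclic pathway. The one new stereocentre, C1, is set by the sense of conrotation, which the C2-symmetric ligand on the chelated copper dictates, while the C8 methyl is remote and equatorial and should add at most a small bias. Closure at C1 and not at the vinylogous C9 is secured by the ring geometry, in which the acyl group is cis to the C1 methyl and trans to C10, so that C2 can reach C1 only. The silyl group secures fast, regiospecific termination, which keeps the cation from Wagner–Meerwein shifts of the C1 substituents to C5 and keeps the vinyl ketone from polymerising or closing onto the enol oxygen in the earlier steps.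

**Step 12**
Reactants: 17 (6R,8aS)-4-hydroxy-6,8a-dimethyl-6,8a-dihydroazulen-3(5H)-one
Product: 18 (6R,8aS)-4-[(tert-butyldimethylsilyl)oxy]-6,8a-dimethyl-6,8a-dihydroazulen-3(5H)-one
Conditions: TBSCl, imidazole, DMF, rt
Reagents that add atoms: tert-butyldimethylsilyl chloride, CC(C)(C)[Si](C)(C)Cl
Why: O-Silylation of the enolised 1,3-diketone should end on O6, because 1,5 oxygen-to-oxygen silyl shifts let the system settle in the isomer that keeps the cyclopentenone carbonyl and an olefin exocyclic to the five-membered ring, the arrangement preferred by 2-acylcyclopentanone enols.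

**Step 13**
Reactants: 18 (6R,8aS)-4-[(tert-butyldimethylsilyl)oxy]-6,8a-dimethyl-6,8a-dihydroazulen-3(5H)-one
Product: 19 (6R,8aR)-4-[(tert-butyldimethylsilyl)oxy]-6,8a-dimethyl-1,2,6,8a-tetrahydroazulen-3(5H)-one
Conditions: [(Ph3P)CuH]6, H2O, toluene, rt
Reagents that add atoms: none
Why: Conjugate reduction by the monovalent copper hydride puts hydride on C2 of the enone only, since the fully substituted, oxygen-bearing C6 terminus, the C4 ketone and the isolated C9=C10 olefin do not react with this reagent, and water protonates the copper enolate at C3.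

**Step 14**
Reactants: 19 (6R,8aR)-4-[(tert-butyldimethylsilyl)oxy]-6,8a-dimethyl-1,2,6,8a-tetrahydroazulen-3(5H)-one; 20 isopropylmagnesium chloride
Product: 22 (3R,3aR,6R,8aR)-3-hydroxy-6,8a-dimethyl-3-(propan-2-yl)-2,3,3a,5,6,8a-hexahydroazulen-4(1H)-one, via tertiary alcohol silyl enol ether 21 (not isolated)
Conditions: CeCl3, i-PrMgCl, THF, −78 °C; AcOH, −78 °C; then Bu4NF, AcOH, THF, 0 °C
Reagents that add atoms: none
Why: The organocerium reagent adds 1,2 to the C4 carbonyl of the vinylogous silyl ester (as in the first stage of a Stork–Danheiser sequence) without enolising it and should enter from the α face, anti to the angular C1 methyl, which sets C4 (OH β, isopropyl α), and buffered fluoride then frees the C6 ketone, whose C5 is protonated and can equilibrate through the enol to the trans-fused ketone (H5 α) that places C6 next to the small hydroxyl and not next to the isopropyl group.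

**Step 15**
Reactants: 22 (3R,3aR,6R,8aR)-3-hydroxy-6,8a-dimethyl-3-(propan-2-yl)-2,3,3a,5,6,8a-hexahydroazulen-4(1H)-one
Product: 23 (3R,3aS,4S,6R,8aR)-6,8a-dimethyl-3-(propan-2-yl)-1,2,3,3a,4,5,6,8a-octahydroazulene-3,4-diol
Conditions: Me4NBH(OAc)3, MeCN/AcOH, −25 °C
Reagents that add atoms: none
Why: In this Evans–Saksena reduction the C4 hydroxyl exchanges onto boron and delivers hydride intramolecularly to the β face of the C6 carbonyl, the face that the axial C1 methyl closes to external hydride, which sets C6 with the α (equatorial) hydroxyl trans to the C4 oxygen.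

**Step 16**
Reactants: 23 (3R,3aS,4S,6R,8aR)-6,8a-dimethyl-3-(propan-2-yl)-1,2,3,3a,4,5,6,8a-octahydroazulene-3,4-diol; 24 4-methoxybenzoyl chloride
Product: 25 (3R,3aS,4S,6R,8aR)-3-hydroxy-6,8a-dimethyl-3-(propan-2-yl)-1,2,3,3a,4,5,6,8a-octahydroazulen-4-yl 4-methoxybenzoate
Conditions: Et3N, DMAP, CH2Cl2, 0 °C → rt
Reagents that add atoms: none
Why: DMAP-catalysed acylation with the acid chloride esterifies the secondary C6 hydroxyl, while the tertiary C4 hydroxyl is too hindered to react.

**Step 17**
Reactants: 25 (3R,3aS,4S,6R,8aR)-3-hydroxy-6,8a-dimethyl-3-(propan-2-yl)-1,2,3,3a,4,5,6,8a-octahydroazulen-4-yl 4-methoxybenzoate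
Product: 26 the 7,8-epoxide of 25 (azulene numbering; C9–C10 in the text numbering) with the oxirane oxygen α, trans to the 8a-methyl and cis to H-3a
Conditions: mCPBA, NaHCO3, CH2Cl2, 0 °C → rt
Reagents that add atoms: 3-chloroperoxybenzoic acid, O=C(OO)c1cccc(Cl)c1
Why: Prilezhaev epoxidation should come from the α face, opposite the axial C1 methyl that covers the β face of the olefin (the C8 methyl is equatorial), which sets the C10 oxygen α.

**Step 18**
Reactants: 26 the α-7,8-epoxide of 25
Product: 29 (3R,3aS,4S,8R,8aS)-3,8-dihydroxy-6,8a-dimethyl-3-(propan-2-yl)-1,2,3,3a,4,5,8,8a-octahydroazulen-4-yl 4-methoxybenzoate, via hydroxy selenide 27 (not isolated), via selenoxide 28 (not isolated)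
Conditions: (PhSe)2, NaBH4, EtOH, rt; 26, 40 °C; then THF, 30% H2O2, pyridine, 0 °C → rt
Reagents that add atoms: none
Why: In this epoxide-to-allylic-alcohol transposition the selenide opens the epoxide by trans-diaxial (Fürst–Plattner) attack at C9, the carbon away from the neopentyl C10, from the β face, and the selenoxide then eliminates syn toward the cis C8 hydrogen and away from the carbinol carbon, which gives the C8=C9 olefin and keeps the 10α hydroxyl.

**Step 19**
Reactants: 29 (3R,3aS,4S,8R,8aS)-3,8-dihydroxy-6,8a-dimethyl-3-(propan-2-yl)-1,2,3,3a,4,5,8,8a-octahydroazulen-4-yl 4-methoxybenzoate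
Product: 30 (3R,3aS,4S,8R,8aS)-8-(acetyloxy)-3-hydroxy-6,8a-dimethyl-3-(propan-2-yl)-1,2,3,3a,4,5,8,8a-octahydroazulen-4-yl 4-methoxybenzoate (CNP0256979.2)
Conditions: Ac2O, DMAP, pyridine, CH2Cl2, rt
Reagents that add atoms: acetic anhydride, CC(=O)OC(C)=O
Why: DMAP-catalysed acetylation takes the secondary allylic C10 hydroxyl and leaves the hindered tertiary C4 hydroxyl free, which completes the target.

**Compound list**
1 | 4-benzyl-1,3-oxazolidin-2-one (one enantiomer; the SMILES of 1, 3 and 5 omit its configuration) | O=C1NC(Cc2ccccc2)CO1 | starting material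
2 | (2E)-but-2-enoyl chloride | C/C=C/C(Cl)=O | starting material
3 | 4-benzyl-3-[(2E)-but-2-enoyl]-1,3-oxazolidin-2-one | C/C=C/C(=O)N1C(Cc2ccccc2)COC1=O | intermediate
4 | vinylmagnesium bromide | C=C[Mg]Br | starting material
5 | 4-benzyl-3-[(3R)-3-methylpent-4-enoyl]-1,3-oxazolidin-2-one | C=C[C@H](C)CC(=O)N1C(Cc2ccccc2)COC1=O | intermediate
6 | methyl (3R)-3-methylpent-4-enoate | C=C[C@H](C)CC(=O)OC | intermediate
7 | methyl (5R)-2-[(2S)-but-3-en-2-yl]-5-methyl-3-oxohept-6-enoate (both C2 epimers) | C=C[C@H](C)CC(=O)C(C(=O)OC)[C@@H](C)C=C | intermediate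
8 | (3R,7R)-3,7-dimethylnona-1,8-dien-5-one | C=C[C@H](C)CC(=O)C[C@@H](C)C=C | intermediate
9 | (3R,6R)-3,6-dimethylcyclohept-4-en-1-one (trans, C2-symmetric) | O=C1C[C@@H](C)C=C[C@H](C)C1 | intermediate
10 | (2E)-3-(trimethylsilyl)prop-2-en-1-ol | C[Si](C)(C)/C=C/CO | starting material
11 | (2E)-3-(trimethylsilyl)prop-2-enal | C[Si](C)(C)/C=C/C=O | intermediate
12 | (3S,6R)-2-[(2E)-1-hydroxy-3-(trimethylsilyl)prop-2-en-1-yl]-3,6-dimethylcyclohept-4-en-1-one (epimers at C2 and carbinol carbon) | O=C1C[C@@H](C)C=C[C@H](C)C1C(O)/C=C/[Si](C)(C)C | intermediate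
13 | (3S,6R)-3,6-dimethyl-2-[(2E)-3-(trimethylsilyl)prop-2-enoyl]cyclohept-4-en-1-one | O=C1C[C@@H](C)C=C[C@H](C)C1C(=O)/C=C/[Si](C)(C)C | intermediate
14 | (3S,6R)-3,6-dimethyl-2-(phenylselanyl)-2-[(2E)-3-(trimethylsilyl)prop-2-enoyl]cyclohept-4-en-1-one, selenium cis to H-3 | O=C1C[C@@H](C)C=C[C@H](C)[C@]1([Se]c2ccccc2)C(=O)/C=C/[Si](C)(C)C | intermediate (not isolated)
15 | selenoxide of 14 | O=C1C[C@@H](C)C=C[C@H](C)[C@]1([Se](=O)c2ccccc2)C(=O)/C=C/[Si](C)(C)C | intermediate (not isolated)
16 | (6R)-3,6-dimethyl-2-[(2E)-3-(trimethylsilyl)prop-2-enoyl]cyclohepta-2,4-dien-1-one | C[Si](C)(C)/C=C/C(=O)C1=C(C)C=C[C@H](C)CC1=O | intermediate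
17 | (6R,8aS)-4-hydroxy-6,8a-dimethyl-6,8a-dihydroazulen-3(5H)-one | O=C1C=C[C@]2(C)C=C[C@H](C)CC(O)=C12 | intermediate
18 | (6R,8aS)-4-[(tert-butyldimethylsilyl)oxy]-6,8a-dimethyl-6,8a-dihydroazulen-3(5H)-one | O=C1C=C[C@]2(C)C=C[C@H](C)CC(O[Si](C)(C)C(C)(C)C)=C12 | intermediate
19 | (6R,8aR)-4-[(tert-butyldimethylsilyl)oxy]-6,8a-dimethyl-1,2,6,8a-tetrahydroazulen-3(5H)-one | O=C1CC[C@]2(C)C=C[C@H](C)CC(O[Si](C)(C)C(C)(C)C)=C12 | intermediate
20 | isopropylmagnesium chloride | CC(C)[Mg]Cl | starting material
21 | (3R,6R,8aR)-4-[(tert-butyldimethylsilyl)oxy]-6,8a-dimethyl-3-(propan-2-yl)-1,2,3,5,6,8a-hexahydroazulen-3-ol | CC(C)[C@]1(O)CC[C@]2(C)C=C[C@H](C)CC(O[Si](C)(C)C(C)(C)C)=C12 | intermediate (not isolated)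
22 | (3R,3aR,6R,8aR)-3-hydroxy-6,8a-dimethyl-3-(propan-2-yl)-2,3,3a,5,6,8a-hexahydroazulen-4(1H)-one (trans-fused) | O=C1C[C@@H](C)C=C[C@@]2(C)CC[C@@](O)(C(C)C)[C@H]12 | intermediate
23 | (3R,3aS,4S,6R,8aR)-6,8a-dimethyl-3-(propan-2-yl)-1,2,3,3a,4,5,6,8a-octahydroazulene-3,4-diol | O[C@H]1C[C@@H](C)C=C[C@@]2(C)CC[C@@](O)(C(C)C)[C@H]12 | intermediate
24 | 4-methoxybenzoyl chloride | COc1ccc(C(Cl)=O)cc1 | starting material
25 | (3R,3aS,4S,6R,8aR)-3-hydroxy-6,8a-dimethyl-3-(propan-2-yl)-1,2,3,3a,4,5,6,8a-octahydroazulen-4-yl 4-methoxybenzoate | COc1ccc(C(=O)O[C@H]2C[C@@H](C)C=C[C@@]3(C)CC[C@@](O)(C(C)C)[C@H]23)cc1 | intermediate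
26 | 7,8-epoxide of 25, oxirane oxygen trans to the 8a-methyl | COc1ccc(C(=O)O[C@H]2C[C@@H](C)[C@H]4O[C@H]4[C@@]3(C)CC[C@@](O)(C(C)C)[C@H]23)cc1 | intermediate
27 | 8α-hydroxy-7β-(phenylselanyl) derivative of 25 (selenium cis to H-6, trans to the C8 hydroxyl) | COc1ccc(C(=O)O[C@H]2C[C@@H](C)[C@H]([Se]c4ccccc4)[C@@H](O)[C@@]3(C)CC[C@@](O)(C(C)C)[C@H]23)cc1 | intermediate (not isolated)
28 | selenoxide of 27 | COc1ccc(C(=O)O[C@H]2C[C@@H](C)[C@H]([Se](=O)c4ccccc4)[C@@H](O)[C@@]3(C)CC[C@@](O)(C(C)C)[C@H]23)cc1 | intermediate (not isolated)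
29 | (3R,3aS,4S,8R,8aS)-3,8-dihydroxy-6,8a-dimethyl-3-(propan-2-yl)-1,2,3,3a,4,5,8,8a-octahydroazulen-4-yl 4-methoxybenzoate | COc1ccc(C(=O)O[C@H]2CC(C)=C[C@@H](O)[C@@]3(C)CC[C@@](O)(C(C)C)[C@H]23)cc1 | intermediate
30 | (3R,3aS,4S,8R,8aS)-8-(acetyloxy)-3-hydroxy-6,8a-dimethyl-3-(propan-2-yl)-1,2,3,3a,4,5,8,8a-octahydroazulen-4-yl 4-methoxybenzoate | COc1ccc(C(=O)O[C@H]2CC(C)=C[C@@H](OC(C)=O)[C@@]3(C)CC[C@@](O)(C(C)C)[C@H]23)cc1 | target

**Step count**
Total: 19 steps. Longest linear sequence: 18 steps (steps 1–6 and 8–19); step 7 is a one-step branch.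

**Steps most likely to fail**

Step 11. The copper chelate may fail to turn over, the ligand may discriminate poorly between the two senses of conrotation at the fully substituted C1, and the vinylsilane may be protodesilylated or the cation may rearrange before or after closure. Fallback: the five-membered ring is built by conjugate addition and aldol closure instead of electrocyclization, setting out from 9. IBX in DMSO at 70 °C should dehydrogenate 9 to (6R)-3,6-dimethylcyclohepta-2,4-dien-1-one F1. A BF3-modified organocopper reagent made from [2-(1,3-dioxolan-2-yl)ethyl]magnesium bromide and CuI (−78 °C) should add 1,4 at C1 to give the keto acetal (3S,6R)-3-[2-(1,3-dioxolan-2-yl)ethyl]-3,6-dimethylcyclohept-4-en-1-one F2. The quaternary centre is then under substrate control from C8, and the C1 epimers are separated at this stage. Aqueous HCl in THF frees the aldehyde, which closes onto C5 by intramolecular aldol addition to the bicyclic ketol (6R,8aR)-3-hydroxy-6,8a-dimethyl-2,3,3a,5,6,8a-hexahydroazulen-4(1H)-one F3. Dess–Martin oxidation gives the diketone (6R,8aR)-6,8a-dimethyl-1,2,6,8a-tetrahydroazulene-3,4(3aH,5H)-dione F4, and silylation as in step 12 brings the material back to the route at 19.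

Step 14. The C1 methyl and C10 flank the C4 carbonyl almost symmetrically, so facial selectivity in the addition may be poor; the hindered nucleophile may enolise or reduce the ketone; and the tertiary aldol may undergo retro-aldol cleavage or dehydration when the C6 ketone is freed. Fallback: the C4 oxygen is installed by hydroxyl-directed epoxidation instead of by carbonyl addition, setting out from 19. The same organocerium addition followed by work-up with 1 M HCl completes the Stork–Danheiser transposition, so both C4 epimers of 21 converge on the dienone (6R,8aR)-6,8a-dimethyl-3-(propan-2-yl)-1,5,6,8a-tetrahydroazulen-4(2H)-one F5. Luche reduction (NaBH4, CeCl3, MeOH) should deliver hydride anti to the angular methyl and give the allylic alcohol (4R,6R,8aR)-6,8a-dimethyl-3-(propan-2-yl)-1,2,4,5,6,8a-hexahydroazulen-4-ol F6. VO(acac)2 with t-BuOOH should epoxidise the C4=C5 olefin on the face of that hydroxyl, giving the 3,3a-epoxy alcohol F7 with the oxirane oxygen cis to the C4 hydroxyl and to the 8a-methyl. Dess–Martin oxidation gives the 3,3a-epoxy-4-ketone F8. SmI2 in THF/MeOH at −78 °C cleaves the C5–O bond and, after protonation at C5, returns the β-hydroxy ketone 22, where the route is rejoined.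

Step 18. Opening of the hindered epoxide may be slow or go to C10, the anisoate may be ethanolysed under the alkoxide-forming conditions, and the product olefin may be epoxidised by perseleninic acid. Fallback: the selenide is introduced by substitution instead of by epoxide opening, setting out from 25. OsO4 (cat.) with N-methylmorpholine N-oxide in acetone/water should dihydroxylate the α face to the 7α,8α-diol F9. MsCl in pyridine at 0 °C should sulfonylate the less hindered C9 hydroxyl selectively to give the 7-mesylate F10. PhSeNa in DMF displaces the mesylate with inversion and gives the hydroxy selenide 27, which is oxidised and eliminated as in step 18 to 29.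

**Further compounds**
F1 | step 11 | (6R)-3,6-dimethylcyclohepta-2,4-dien-1-one | O=C1C=C(C)C=C[C@H](C)C1
F2 | step 11 | (3S,6R)-3-[2-(1,3-dioxolan-2-yl)ethyl]-3,6-dimethylcyclohept-4-en-1-one | O=C1C[C@](C)(CCC2OCCO2)C=C[C@H](C)C1
F3 | step 11 | (6R,8aR)-3-hydroxy-6,8a-dimethyl-2,3,3a,5,6,8a-hexahydroazulen-4(1H)-one (C3 and C3a epimers) | O=C1C[C@@H](C)C=C[C@@]2(C)CCC(O)C12
F4 | step 11 | (6R,8aR)-6,8a-dimethyl-1,2,6,8a-tetrahydroazulene-3,4(3aH,5H)-dione | O=C1C[C@@H](C)C=C[C@@]2(C)CCC(=O)C12
F5 | step 14 | (6R,8aR)-6,8a-dimethyl-3-(propan-2-yl)-1,5,6,8a-tetrahydroazulen-4(2H)-one | O=C1C[C@@H](C)C=C[C@@]2(C)CCC(C(C)C)=C12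
F6 | step 14 | (4R,6R,8aR)-6,8a-dimethyl-3-(propan-2-yl)-1,2,4,5,6,8a-hexahydroazulen-4-ol | O[C@@H]1C[C@@H](C)C=C[C@@]2(C)CCC(C(C)C)=C12
F7 | step 14 | 3,3a-epoxide of F6 with the oxirane oxygen cis to the C4 hydroxyl and to the 8a-methyl | O[C@@H]1C[C@@H](C)C=C[C@@]2(C)CC[C@]3(C(C)C)O[C@]123
F8 | step 14 | 3,3a-epoxy-4-ketone derived from F7 | O=C1C[C@@H](C)C=C[C@@]2(C)CC[C@]3(C(C)C)O[C@]123
F9 | step 18 | 7α,8α-dihydroxy derivative of 25 (both hydroxyls trans to the 8a-methyl) | COc1ccc(C(=O)O[C@H]2C[C@@H](C)[C@@H](O)[C@@H](O)[C@@]3(C)CC[C@@](O)(C(C)C)[C@H]23)cc1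
F10 | step 18 | 7-O-methanesulfonate of F9 | COc1ccc(C(=O)O[C@H]2C[C@@H](C)[C@@H](OS(C)(=O)=O)[C@@H](O)[C@@]3(C)CC[C@@](O)(C(C)C)[C@H]23)cc1
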